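**Strategy.** The cyclopentane ring (C4a, C5, C6, C7, C7a) and the piperidine ring are folded from one chain in a titanium-mediated enyne cyclization/acylation. A but-2-ynyl arm on nitrogen adds to the β-carbon of an unsaturated δ-lactone (C7a–C4a), and the alkenyl–titanium bond then attacks the lactone carbonyl (C7–C6). The step exploits that C6 bears oxygen and C7 a methyl group: C6 is the lactone carbonyl, C7 the methyl-bearing alkyne carbon. The lactone ties the future C4 methyl carbon to C6 through oxygen, which enforces cis delivery and the 4,4a configuration from an organocatalytically set C4 stereocentre, and is expelled in the same operation. Hydrogenation, reduction and Mitsunobu esterification finish.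

Key step: step 6

Remark: atom labels C1–C7a are those of the cyclopenta[c]pyridine core of the target (C1, N2, C3, C4, C4a, C5, C6, C7, C7a).

Step 1
Reactants: 1 3,3-diethoxypropan-1-amine; 2 methyl chloroformate
Product: 3 methyl N-(3,3-diethoxypropyl)carbamate
Conditions: Et3N, CH2Cl2, 0 °C to rt
Reagents that add atoms: none
Why: N-acylation of the primary amine (carbamate formation); the carbamate carbon is the future N-methyl carbon and the acetal masks the aldehyde.

Step 2
Reactants: 3 methyl N-(3,3-diethoxypropyl)carbamate; 4 1-bromobut-2-yne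
Product: 5 methyl N-(but-2-yn-1-yl)-N-(3,3-diethoxypropyl)carbamate
Conditions: NaH, DMF, 0 °C to rt
Reagents that add atoms: none
Why: SN2 N-alkylation of the carbamate anion with a reactive propargylic bromide installs C1, C7a, C7 and the C7 methyl group.

Step 3
Reactants: 5 methyl N-(but-2-yn-1-yl)-N-(3,3-diethoxypropyl)carbamate
Product: 6 methyl N-(but-2-yn-1-yl)-N-(3-oxopropyl)carbamate
Conditions: 1 M HCl, THF, rt
Reagents that add atoms: water, O
Why: acid-catalysed acetal hydrolysis frees the aldehyde while carbamate and alkyne are inert.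

Step 4
Reactants: 6 methyl N-(but-2-yn-1-yl)-N-(3-oxopropyl)carbamate; 7 formaldehyde (37% aqueous)
Product: 8 methyl N-(but-2-yn-1-yl)-N-[(2R)-2-formyl-3-hydroxypropyl]carbamate
Conditions: (S)-α,α-diphenylprolinol trimethylsilyl ether (10 mol%), pH 7 phosphate buffer, toluene, rt; used crude
Reagents that add atoms: none
Why: enamine-catalysed α-hydroxymethylation (crossed aldol with formaldehyde), in which the diphenyl(silyloxy)methyl group shields one face of the (E)-enamine so that formaldehyde should add to the Si face and set the future C4 as (R).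

Step 5
Reactants: 8 methyl N-(but-2-yn-1-yl)-N-[(2R)-2-formyl-3-hydroxypropyl]carbamate; 9 ketenylidenetriphenylphosphorane (Bestmann ylide)
Product: 11 methyl N-(but-2-yn-1-yl)-N-{[(3R)-6-oxo-3,6-dihydro-2H-pyran-3-yl]methyl}carbamate, via ylide ester 10 (not isolated)
Conditions: toluene, 60 °C
Reagents that add atoms: none
Why: the hydroxyl adds to the cumulated ylide and the ester ylide closes by intramolecular Wittig olefination, which can only give the (Z)-alkene of the six-membered lactone, under neutral conditions that should spare the α-stereocentre.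

Step 6
Reactants: 11 methyl N-(but-2-yn-1-yl)-N-{[(3R)-6-oxo-3,6-dihydro-2H-pyran-3-yl]methyl}carbamate
Product: 13 methyl (4R,4aS)-4-(hydroxymethyl)-7-methyl-6-oxo-1,3,4,4a,5,6-hexahydro-2H-cyclopenta[c]pyridine-2-carboxylate, via titanacyclopentene 12 (not isolated)
Conditions: Ti(OiPr)4 (1.3 equiv), i-PrMgCl (2.6 equiv), Et2O, −78 to −50 °C; then 11, −50 to 0 °C; then 1 M HCl
Reagents that add atoms: none
Why: The alkyne displaces propene from the divalent titanium complex (η2-propene)Ti(OiPr)2 to give a titanacyclopropene, which inserts the lactone C=C so that C7a bonds to the β-carbon C4a and titanium sits on the α-carbon C5 (titanacyclopentene 12); on warming, the alkenyl–titanium bond at C7 adds to the lactone carbonyl C6 and the tetrahedral intermediate collapses with loss of the ring alkoxide, unveiling the cyclopentenone and the C4 hydroxymethyl group. The closest known reaction type is the low-valent titanium alkoxide-mediated tandem cyclization of alkyl 2-en-ynoates to bicyclic enones (oxidative enyne cyclization, then intramolecular nucleophilic acyl substitution), here applied to a cyclic (Z)-enoate. The piperidine ring closes by a 6-exo insertion (C5 and C7 stay outside the new ring) and the cyclopentenone by a 5-exo-trig attack on the carbonyl followed by opening of the lactone. The only new stereocentre, C4a, is controlled by C4: the tether hangs from the lactone carbon next to the alkene, so C7a can reach only the face of C4a syn to the CH2N arm, which gives the cis-fused titanabicycle and, once the lactone is opened, the 4,4a relationship of the target. The step needs complexation of the alkyne in preference to the two carbonyl groups (the reagent is preformed cold and exchanges fastest with alkynes), β-regioselectivity (secured by the ester, which draws titanium to the α-carbon, and by the six-membered tether) and acylation before work-up (secured by warming to 0 °C, where unhindered alkyl esters are attacked by the alkenyl–titanium bond).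

Step 7
Reactants: 13 methyl (4R,4aS)-4-(hydroxymethyl)-7-methyl-6-oxo-1,3,4,4a,5,6-hexahydro-2H-cyclopenta[c]pyridine-2-carboxylate
Product: 14 methyl (4R,4aS)-4-(iodomethyl)-7-methyl-6-oxo-1,3,4,4a,5,6-hexahydro-2H-cyclopenta[c]pyridine-2-carboxylate
Conditions: PPh3, I2, imidazole, CH2Cl2, 0 °C to rt
Reagents that add atoms: iodine, II
Why: Appel iodination converts the primary alcohol into the iodide under neutral conditions that leave the enone and its γ-stereocentre C4a untouched.

Step 8
Reactants: 14 methyl (4R,4aS)-4-(iodomethyl)-7-methyl-6-oxo-1,3,4,4a,5,6-hexahydro-2H-cyclopenta[c]pyridine-2-carboxylate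
Product: 16 methyl (4R,4aS,7S,7aR)-4,7-dimethyl-6-oxooctahydro-2H-cyclopenta[c]pyridine-2-carboxylate, via C7 epimer 15 (not isolated)
Conditions: H2 (5 bar), Pd/C, Et3N, MeOH, rt; then DBU, rt
Reagents that add atoms: none
Why: heterogeneous hydrogenation should add hydrogen to the tetrasubstituted enone from the face of H4a, away from the piperidine ring, making the ring fusion cis (C7a) while the C–I bond is hydrogenolysed to the C4 methyl group, and DBU then epimerizes the kinetic C7 epimer 15 to the more stable ketone with the methyl group trans to C1.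

Step 9
Reactants: 16 methyl (4R,4aS,7S,7aR)-4,7-dimethyl-6-oxooctahydro-2H-cyclopenta[c]pyridine-2-carboxylate
Product: 17 (4R,4aS,6S,7S,7aR)-2,4,7-trimethyloctahydro-1H-cyclopenta[c]pyridin-6-ol (6-epi-incarvilline)
Conditions: LiAlH4, THF, 0 °C to reflux; aqueous NaOH work-up
Reagents that add atoms: none
Why: LiAlH4 reduces the methyl carbamate to the N-methyl amine and the ketone to the alcohol, and the small hydride should attack C6 from the convex face (that of H4a and H7a), as in 2-methylcyclopentanone reductions, placing the hydroxyl trans to the C7 methyl group (6S).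

Step 10
Reactants: 18 (S)-citronellol
Product: 19 tert-butyl{[(3S)-3,7-dimethyloct-6-en-1-yl]oxy}dimethylsilane
Conditions: TBSCl, imidazole, DMF, rt
Reagents that add atoms: tert-butyldimethylsilyl chloride, CC(C)(C)[Si](C)(C)Cl
Why: silylation of the primary alcohol protects it through the oxidation, olefination and Mitsunobu steps.

Step 11
Reactants: 19 tert-butyl{[(3S)-3,7-dimethyloct-6-en-1-yl]oxy}dimethylsilane
Product: 21 (4S)-6-[(tert-butyldimethylsilyl)oxy]-4-methylhexanal, via ozonide 20 (not isolated)
Conditions: O3, CH2Cl2, −78 °C; then PPh3, −78 °C to rt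
Reagents that add atoms: ozone, [O-][O+]=O
Why: ozonolysis with reductive work-up cleaves the trisubstituted alkene to the aldehyde without touching the methyl-bearing stereocentre.

Step 12
Reactants: 21 (4S)-6-[(tert-butyldimethylsilyl)oxy]-4-methylhexanal; 22 ethyl 2-(triphenyl-λ5-phosphanylidene)propanoate
Product: 23 ethyl (2E,6S)-8-[(tert-butyldimethylsilyl)oxy]-2,6-dimethyloct-2-enoate
Conditions: toluene, 80 °C
Reagents that add atoms: none
Why: Wittig olefination with the stabilized α-methyl ylide should give the (E)-trisubstituted enoate under thermodynamic control of the oxaphosphetane.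

Step 13
Reactants: 23 ethyl (2E,6S)-8-[(tert-butyldimethylsilyl)oxy]-2,6-dimethyloct-2-enoate
Product: 24 (2E,6S)-8-[(tert-butyldimethylsilyl)oxy]-2,6-dimethyloct-2-enoic acid
Conditions: LiOH, THF/MeOH/H2O, rt; then 1 M HCl to pH 4, 0 °C
Reagents that add atoms: lithium hydroxide, [Li+].[OH-]
Why: saponification of the ethyl ester leaves the silyl ether and the alkene geometry intact.

Step 14
Reactants: 17 (4R,4aS,6S,7S,7aR)-2,4,7-trimethyloctahydro-1H-cyclopenta[c]pyridin-6-ol; 24 (2E,6S)-8-[(tert-butyldimethylsilyl)oxy]-2,6-dimethyloct-2-enoic acid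
Product: 25 (4R,4aS,6R,7S,7aR)-2,4,7-trimethyloctahydro-1H-cyclopenta[c]pyridin-6-yl (2E,6S)-8-[(tert-butyldimethylsilyl)oxy]-2,6-dimethyloct-2-enoate
Conditions: PPh3, DIAD, THF, 0 °C to rt
Reagents that add atoms: none
Why: Mitsunobu esterification displaces the oxyphosphonium ion with the carboxylate by SN2, inverting C6 from (S) to (R), and tolerates the tertiary amine and the silyl ether.

Step 15
Reactants: 25 (4R,4aS,6R,7S,7aR)-2,4,7-trimethyloctahydro-1H-cyclopenta[c]pyridin-6-yl (2E,6S)-8-[(tert-butyldimethylsilyl)oxy]-2,6-dimethyloct-2-enoate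
Product: 26 (4R,4aS,6R,7S,7aR)-2,4,7-trimethyloctahydro-1H-cyclopenta[c]pyridin-6-yl (2E,6S)-8-hydroxy-2,6-dimethyloct-2-enoate (CNP0306711.1)
Conditions: HF·pyridine, THF, 0 °C to rt; NaHCO3 work-up
Reagents that add atoms: none
Why: fluoride cleavage of the primary silyl ether leaves the enoate ester and all stereocentres untouched.

**Compound list**

1 | 3,3-diethoxypropan-1-amine | NCCC(OCC)OCC | starting material
2 | methyl chloroformate | COC(=O)Cl | starting material
3 | methyl N-(3,3-diethoxypropyl)carbamate | COC(=O)NCCC(OCC)OCC | intermediate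
4 | 1-bromobut-2-yne | CC#CCBr | starting material
5 | methyl N-(but-2-yn-1-yl)-N-(3,3-diethoxypropyl)carbamate | COC(=O)N(CC#CC)CCC(OCC)OCC | intermediate
6 | methyl N-(but-2-yn-1-yl)-N-(3-oxopropyl)carbamate | COC(=O)N(CC#CC)CCC=O | intermediate
7 | formaldehyde | C=O | starting material
8 | methyl N-(but-2-yn-1-yl)-N-[(2R)-2-formyl-3-hydroxypropyl]carbamate | O=C[C@@H](CO)CN(CC#CC)C(=O)OC | intermediate
9 | ketenylidenetriphenylphosphorane (Bestmann ylide) | O=C=C=P(c1ccccc1)(c1ccccc1)c1ccccc1 | starting material
10 | (2R)-3-[but-2-yn-1-yl(methoxycarbonyl)amino]-2-formylpropyl 2-(triphenyl-λ5-phosphanylidene)acetate (ylide ester) | O=C[C@@H](COC(=O)C=P(c1ccccc1)(c1ccccc1)c1ccccc1)CN(CC#CC)C(=O)OC | intermediate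
11 | methyl N-(but-2-yn-1-yl)-N-{[(3R)-6-oxo-3,6-dihydro-2H-pyran-3-yl]methyl}carbamate | O=C1C=C[C@H](CN(CC#CC)C(=O)OC)CO1 | intermediate
12 | titanacyclopentene: diisopropoxytitanium bridging C7 and C5 of the cis-fused pyridine–lactone bicycle, lactone intact | CC1=C2CN(C(=O)OC)C[C@@H]3COC(=O)[C@H]([Ti]1(OC(C)C)OC(C)C)[C@H]23 | intermediate
13 | methyl (4R,4aS)-4-(hydroxymethyl)-7-methyl-6-oxo-1,3,4,4a,5,6-hexahydro-2H-cyclopenta[c]pyridine-2-carboxylate | O=C1C[C@H]2[C@@H](CO)CN(C(=O)OC)CC2=C1C | intermediate
14 | methyl (4R,4aS)-4-(iodomethyl)-7-methyl-6-oxo-1,3,4,4a,5,6-hexahydro-2H-cyclopenta[c]pyridine-2-carboxylate | O=C1C[C@H]2[C@@H](CI)CN(C(=O)OC)CC2=C1C | intermediate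
15 | methyl (4R,4aS,7R,7aR)-4,7-dimethyl-6-oxooctahydro-2H-cyclopenta[c]pyridine-2-carboxylate (C7 epimer) | O=C1C[C@@H]2[C@@H](CN(C(=O)OC)C[C@@H]2C)[C@H]1C | intermediate
16 | methyl (4R,4aS,7S,7aR)-4,7-dimethyl-6-oxooctahydro-2H-cyclopenta[c]pyridine-2-carboxylate | O=C1C[C@@H]2[C@@H](CN(C(=O)OC)C[C@@H]2C)[C@@H]1C | intermediate
17 | (4R,4aS,6S,7S,7aR)-2,4,7-trimethyloctahydro-1H-cyclopenta[c]pyridin-6-ol (6-epi-incarvilline) | O[C@H]1C[C@@H]2[C@@H](CN(C)C[C@@H]2C)[C@@H]1C | intermediate
18 | (S)-citronellol | CC(C)=CCC[C@H](C)CCO | starting material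
19 | tert-butyl{[(3S)-3,7-dimethyloct-6-en-1-yl]oxy}dimethylsilane | CC(C)=CCC[C@H](C)CCO[Si](C)(C)C(C)(C)C | intermediate
20 | ozonide (3,3-dimethyl-1,2,4-trioxolane carrying the silyloxy chain at C5; acetal carbon unassigned) | CC1(C)OOC(CC[C@H](C)CCO[Si](C)(C)C(C)(C)C)O1 | intermediate
21 | (4S)-6-[(tert-butyldimethylsilyl)oxy]-4-methylhexanal | O=CCC[C@H](C)CCO[Si](C)(C)C(C)(C)C | intermediate
22 | ethyl 2-(triphenyl-λ5-phosphanylidene)propanoate | CCOC(=O)C(C)=P(c1ccccc1)(c1ccccc1)c1ccccc1 | starting material
23 | ethyl (2E,6S)-8-[(tert-butyldimethylsilyl)oxy]-2,6-dimethyloct-2-enoate | C/C(=C\CC[C@H](C)CCO[Si](C)(C)C(C)(C)C)C(=O)OCC | intermediate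
24 | (2E,6S)-8-[(tert-butyldimethylsilyl)oxy]-2,6-dimethyloct-2-enoic acid | C/C(=C\CC[C@H](C)CCO[Si](C)(C)C(C)(C)C)C(=O)O | intermediate
25 | (4R,4aS,6R,7S,7aR)-2,4,7-trimethyloctahydro-1H-cyclopenta[c]pyridin-6-yl (2E,6S)-8-[(tert-butyldimethylsilyl)oxy]-2,6-dimethyloct-2-enoate | C/C(=C\CC[C@H](C)CCO[Si](C)(C)C(C)(C)C)C(=O)O[C@@H]1C[C@@H]2[C@@H](CN(C)C[C@@H]2C)[C@@H]1C | intermediate
26 | (4R,4aS,6R,7S,7aR)-2,4,7-trimethyloctahydro-1H-cyclopenta[c]pyridin-6-yl (2E,6S)-8-hydroxy-2,6-dimethyloct-2-enoate | C/C(=C\CC[C@H](C)CCO)C(=O)O[C@@H]1C[C@@H]2[C@@H](CN(C)C[C@@H]2C)[C@@H]1C | target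

**Step count.** 15 steps in total. The longest linear sequence is 11 steps (steps 1–9, 14, 15); the acid 24 is made in 4 steps (10–13).

**Steps most likely to fail**

Step 6. The alkenyl–titanium bond may be protonated on work-up before it has acylated the lactone (a ring alkoxide is a poorer leaving group than in open-chain esters), or the low-valent reagent may attack the lactone carbonyl before it binds the alkyne. The fallback sets out from 11 and returns at 13. Copper-catalysed borylative cyclization (CuCl, Xantphos, NaOtBu, B2pin2, t-BuOH, THF, rt) adds boron and copper syn across the alkyne with boron on the methyl-bearing carbon; the alkenylcopper adds to the lactone β-carbon from the same face as in step 6 and should give the cis-fused lactone alkenylboronate F1. Iododeboronation with retention (NaOH, I2, THF, 0 °C) gives the alkenyl iodide F2. Iodine–lithium exchange (t-BuLi, THF, −78 °C) then releases an alkenyllithium held next to the lactone carbonyl, which acylates it with ring opening (Parham-type cyclization) to give 13.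

Step 4. The β-hydroxy aldehyde may dehydrate to the 2-methylene aldehyde, or lose enantiopurity by enolization under amine catalysis or during lactone formation. The fallback sets out from 6 and returns at 11, bypassing 8. Condensation with (R)-1-amino-2-(methoxymethyl)pyrrolidine gives the RAMP hydrazone F3. Deprotonation (LiN(i-Pr)2, THF, −78 °C) and alkylation of the azaenolate with 4-methoxybenzyl chloromethyl ether gives the α-branched hydrazone F4 under auxiliary control. Aqueous oxalic acid/Et2O releases the aldehyde F5 without epimerization. Still–Gennari olefination (methyl bis(2,2,2-trifluoroethyl)phosphonoacetate, KN(SiMe3)2, 18-crown-6, THF, −78 °C) gives the (Z)-enoate F6. DDQ (CH2Cl2/pH 7 buffer) removes the PMB group and the hydroxy (Z)-ester lactonizes (catalytic camphorsulfonic acid) to 11.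

Step 9. Hydride delivery to the C6 ketone may be poorly face-selective, because the C7 methyl group sits on the otherwise favoured convex face, which would give a mixture of C6 epimers. The fallback sets out from 16 and returns at 25 with the opposite logic. LiBH(s-Bu)3 (THF, −78 °C), forced by its bulk to attack anti to the C7 methyl group, should give the (6R)-hydroxy carbamate F7. LiAlH4 (THF, reflux) converts the carbamate into the N-methyl amine, incarvilline F8. Yamaguchi esterification with acid 24 (2,4,6-trichlorobenzoyl chloride, Et3N, then DMAP, toluene), which retains configuration at C6, gives 25.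

**Further compounds**

F1 | step 6 | cis-fused pyridine–lactone bicycle (lactone stereocentres as in 12) with a (Z)-1-(pinacolboryl)ethylidene group at C7a, boron cis to C4a | C/C(B1OC(C)(C)C(C)(C)O1)=C2\CN(C(=O)OC)C[C@@H]3COC(=O)C[C@H]23
F2 | step 6 | the same bicycle with an (E)-1-iodoethylidene group at C7a, iodine cis to C4a | C/C(I)=C2\CN(C(=O)OC)C[C@@H]3COC(=O)C[C@H]23
F3 | step 4 | (E)-RAMP hydrazone of aldehyde 6 | COC[C@H]1CCCN1/N=C/CCN(CC#CC)C(=O)OC
F4 | step 4 | RAMP hydrazone of the α-[(4-methoxybenzyloxy)methyl] aldehyde, new stereocentre arranged as in 8 | COC[C@H]1CCCN1/N=C/[C@@H](COCc2ccc(OC)cc2)CN(CC#CC)C(=O)OC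
F5 | step 4 | methyl N-(but-2-yn-1-yl)-N-{(2R)-2-formyl-3-[(4-methoxybenzyl)oxy]propyl}carbamate | O=C[C@@H](COCc1ccc(OC)cc1)CN(CC#CC)C(=O)OC
F6 | step 4 | methyl (2Z,4R)-5-[but-2-yn-1-yl(methoxycarbonyl)amino]-4-{[(4-methoxybenzyl)oxy]methyl}pent-2-enoate | COC(=O)/C=C\[C@@H](COCc1ccc(OC)cc1)CN(CC#CC)C(=O)OC
F7 | step 9 | methyl (4R,4aS,6R,7S,7aR)-6-hydroxy-4,7-dimethyloctahydro-2H-cyclopenta[c]pyridine-2-carboxylate | O[C@@H]1C[C@@H]2[C@@H](CN(C(=O)OC)C[C@@H]2C)[C@@H]1C
F8 | step 9 | (4R,4aS,6R,7S,7aR)-2,4,7-trimethyloctahydro-1H-cyclopenta[c]pyridin-6-ol (incarvilline) | O[C@@H]1C[C@@H]2[C@@H](CN(C)C[C@@H]2C)[C@@H]1C
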